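The flavone is opened across ring A: C8–C8a, C7–C8, C5–C6 and C4a–C5 are made in one operation, a Danheiser benzannulation between a pyranonyl diazomethyl ketone and a silyloxyalkyne. The step exploits the meta oxygens on C5 and C7 of ring A and the fusion of ring A to the pyranone (ring C) through C4a–C8a, which is the C3=C2 double bond of the precursor. It should deliver ring A with O5 free and O7 silylated. The precursor is a 4-pyranone carrying the diazoacetyl group at C2 and ring B at C6, with O3' as allyl ether and O4' as benzyl ether, so that O7 and O3' can be bared together for sulfation.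

Key step: step 8

Assumption: the sulfate half-esters are drawn as free acids, as in the target; on the bench they would be handled as sodium salts and the acid form released at the end on a sulfonic acid resin.

Step 1
Reactants: 1 3',4'-dihydroxyacetophenone
Product: 2 1-[4-(benzyloxy)-3-hydroxyphenyl]ethanone
Conditions: BnBr (1.05 equiv), NaHCO3, NaI (cat.), DMF, 40 °C
Reagents that add atoms: benzyl bromide, BrCc1ccccc1
Why: Williamson etherification; the 4-hydroxyl, para to the acetyl group, is the more acidic phenol, so the weak base should ionise it alone and benzylation should stop at the 4-ether.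

Step 2
Reactants: 2 1-[4-(benzyloxy)-3-hydroxyphenyl]ethanone
Product: 3 1-[3-(allyloxy)-4-(benzyloxy)phenyl]ethanone
Conditions: allyl bromide, K2CO3, DMF, 25 °C
Reagents that add atoms: allyl bromide, C=CCBr
Why: Williamson etherification of the only remaining phenol, so no selectivity question arises.

Step 3
Reactants: 3 1-[3-(allyloxy)-4-(benzyloxy)phenyl]ethanone
Product: 4 1-[3-(allyloxy)-4-(benzyloxy)phenyl]butane-1,3-dione
Conditions: NaH (2.5 equiv), EtOAc (5 equiv), THF, 0 → 60 °C; then aq. HCl
Reagents that add atoms: ethyl acetate, CCOC(C)=O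
Why: Crossed Claisen condensation of the ketone enolate with ethyl acetate, driven by formation of the stable 1,3-diketonate.

Step 4
Reactants: 4 1-[3-(allyloxy)-4-(benzyloxy)phenyl]butane-1,3-dione; 5 diethyl oxalate
Product: 7 ethyl 6-[3-(allyloxy)-4-(benzyloxy)phenyl]-4-oxo-4H-pyran-2-carboxylate, via triketo ester 6 (not isolated)
Conditions: NaOEt (2.5 equiv), EtOH–THF, 0 → 50 °C; then HCl (conc.), EtOH, 70 °C
Reagents that add atoms: none
Why: Claisen condensation with the non-enolisable oxalate should occur at the terminal methyl group, the only site that leads to a stable delocalised enolate, and acid then cyclodehydrates the 1,3,5-tricarbonyl chain to the 4-pyranone (the classical comanic ester synthesis).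

Step 5
Reactants: 7 ethyl 6-[3-(allyloxy)-4-(benzyloxy)phenyl]-4-oxo-4H-pyran-2-carboxylate
Product: 8 6-[3-(allyloxy)-4-(benzyloxy)phenyl]-4-oxo-4H-pyran-2-carboxylic acid
Conditions: LiOH·H2O (1.1 equiv), THF–H2O, 0 °C; then aq. HCl to pH 2
Reagents that add atoms: lithium hydroxide, [Li+].[OH-] (hydroxide oxygen of the acid)
Why: Saponification of an ester activated by the electron-poor pyranone; one equivalent of hydroxide at 0 °C should hydrolyse it faster than it opens the ring.

Step 6
Reactants: 8 6-[3-(allyloxy)-4-(benzyloxy)phenyl]-4-oxo-4H-pyran-2-carboxylic acid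
Product: 10 2-(diazoacetyl)-6-[3-(allyloxy)-4-(benzyloxy)phenyl]-4H-pyran-4-one, via acid chloride 9 (not isolated)
Conditions: (COCl)2 (1.5 equiv), DMF (cat.), CH2Cl2, 0 → 25 °C; concentrate; then CH2N2 (3 equiv), Et2O–CH2Cl2, −10 → 0 °C
Reagents that add atoms: diazomethane, C=[N+]=[N-]; oxalyl chloride, O=C(Cl)C(=O)Cl (supplies the chlorine of 9 only)
Why: Acid chloride formation and C-acylation of diazomethane (first stage of an Arndt–Eistert sequence), with a second equivalent of diazomethane taking up HCl; the acid has no α-hydrogen, and short contact at low temperature should spare the pyranone double bonds.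

Step 7
Reactants: 11 3-phenylisoxazole; 12 triisopropylsilyl trifluoromethanesulfonate
Product: 15 (triisopropylsilyloxy)ethyne, via lithioisoxazole 13 (not isolated), via lithium ethynolate 14 (not isolated)
Conditions: n-BuLi (1.0 equiv), THF, −78 → −20 °C; then 12, −78 → 0 °C; pentane, filtration, short-path distillation
Reagents that add atoms: n-butyllithium, [Li]CCCC (supplies the lithium of 13 and 14 only)
Why: Deprotonation at C5 triggers the cycloreversion of 5-lithioisoxazoles to a nitrile and a lithium ynolate, and the hard, bulky silyl triflate should silylate the ambident ynolate on oxygen.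

Step 8
Reactants: 10 2-(diazoacetyl)-6-[3-(allyloxy)-4-(benzyloxy)phenyl]-4H-pyran-4-one; 15 (triisopropylsilyloxy)ethyne (2 equiv)
Product: 19 3'-O-allyl-4'-O-benzyl-7-O-(triisopropylsilyl)luteolin, via pyranonylketene 16 (not isolated), via silyloxycyclobutenone 17 (not isolated), via dienylketene 18 (not isolated)
Conditions: hν (LED, 405–450 nm), degassed ClCH2CH2Cl, 20 °C; then 80 °C
Reagents that add atoms: none
Why: Proposed new method: light expels N2 from 10 with a 1,2-shift of the pyranonyl group (Wolff rearrangement) to give ketene 16, whose carbonyl carbon is attacked by the nucleophilic CH terminus of 15 in a [2+2] cycloaddition to cyclobutenone 17; thermal four-electron electrocyclic opening gives dienylketene 18, and six-electron electrocyclization of the ketene carbon onto pyranone C3 followed by enolisation gives the C5 phenol of 19. The closest known reaction is the Danheiser benzannulation of aryl, heteroaryl and alkenyl diazomethyl ketones with silyloxyalkynes; new here is that the C2=C3 bond of a 4-pyranone serves as the alkene of the vinylketene, which is reasonable because that bond is only weakly aromatic and the acyl-conjugated ketene is more electrophilic than the known cases. Ring A is closed by the 6π electrocyclization (C4a–C5), after the Wolff shift has made C8–C8a and the [2+2] addition has made C5–C6 and C7–C8. No stereocentre is formed in 19; the one in 17 is racemic and is lost on ring opening. The regiochemistry needed, silyloxy at C7 meta to the C5 hydroxyl, follows from the polarisation of the ynol ether, and closure can only occur at C3 because the other neighbour of the ketene-bearing carbon is the ring oxygen. Light of 405–450 nm is chosen so that only the diazo chromophore absorbs, which should spare the aryl pyranone, the allyl aryl ether and the flavone product.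

Step 9
Reactants: 19 3'-O-allyl-4'-O-benzyl-7-O-(triisopropylsilyl)luteolin
Product: 21 4'-O-benzylluteolin, via silyl ether 20 (not isolated)
Conditions: Pd(PPh3)4 (5 mol %), morpholine (10 equiv), THF, 25 °C; then Bu4NF–AcOH (1.5 equiv each), 0 → 25 °C
Reagents that add atoms: none
Why: Tsuji–Trost-type deallylation, in which zerovalent palladium ionises the aryl allyl ether and morpholine traps the allyl fragment while O7 is still silylated, so ring A should not be C-allylated; buffered fluoride then cleaves the aryl silyl ether.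

Step 10
Reactants: 21 4'-O-benzylluteolin
Product: 22 4'-O-benzylluteolin 7,3'-bis(hydrogen sulfate)
Conditions: SO3·pyridine (8 equiv), pyridine, 25 → 45 °C; then aq. NaHCO3, Sephadex LH-20
Reagents that add atoms: sulfur trioxide–pyridine complex, [O-]S(=O)(=O)[n+]1ccccc1
Why: O-Sulfation of phenols with an SO3–amine complex; the 7- and 3'-hydroxyls should react, whereas the 5-hydroxyl is held in a hydrogen bond to the C4 carbonyl and should stay free.

Step 11
Reactants: 22 4'-O-benzylluteolin 7,3'-bis(hydrogen sulfate)
Product: 23 luteolin 7,3'-disulfate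
Conditions: H2 (1 atm), Pd/C (10 wt %), MeOH–H2O, 25 °C; then sulfonic acid resin (H+ form), 0 °C, lyophilisation
Reagents that add atoms: none
Why: Hydrogenolysis of the benzyl aryl ether on Pd/C; aryl sulfate monoesters and the flavone C2=C3 bond should be inert at 1 atm, and using the sodium salt keeps pyridine away from the catalyst.

Compound list
1 | 3',4'-dihydroxyacetophenone | CC(=O)c1ccc(O)c(O)c1 | starting material
2 | 1-[4-(benzyloxy)-3-hydroxyphenyl]ethanone | CC(=O)c1ccc(OCc2ccccc2)c(O)c1 | intermediate
3 | 1-[3-(allyloxy)-4-(benzyloxy)phenyl]ethanone | CC(=O)c1ccc(OCc2ccccc2)c(OCC=C)c1 | intermediate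
4 | 1-[3-(allyloxy)-4-(benzyloxy)phenyl]butane-1,3-dione | CC(=O)CC(=O)c1ccc(OCc2ccccc2)c(OCC=C)c1 | intermediate
5 | diethyl oxalate | CCOC(=O)C(=O)OCC | starting material
6 | ethyl 6-[3-(allyloxy)-4-(benzyloxy)phenyl]-2,4,6-trioxohexanoate (not isolated) | CCOC(=O)C(=O)CC(=O)CC(=O)c1ccc(OCc2ccccc2)c(OCC=C)c1 | intermediate
7 | ethyl 6-[3-(allyloxy)-4-(benzyloxy)phenyl]-4-oxo-4H-pyran-2-carboxylate | CCOC(=O)c1cc(=O)cc(-c2ccc(OCc3ccccc3)c(OCC=C)c2)o1 | intermediate
8 | 6-[3-(allyloxy)-4-(benzyloxy)phenyl]-4-oxo-4H-pyran-2-carboxylic acid | OC(=O)c1cc(=O)cc(-c2ccc(OCc3ccccc3)c(OCC=C)c2)o1 | intermediate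
9 | 6-[3-(allyloxy)-4-(benzyloxy)phenyl]-4-oxo-4H-pyran-2-carbonyl chloride (not isolated) | O=C(Cl)c1cc(=O)cc(-c2ccc(OCc3ccccc3)c(OCC=C)c2)o1 | intermediate
10 | 2-(diazoacetyl)-6-[3-(allyloxy)-4-(benzyloxy)phenyl]-4H-pyran-4-one | [N-]=[N+]=CC(=O)c1cc(=O)cc(-c2ccc(OCc3ccccc3)c(OCC=C)c2)o1 | intermediate
11 | 3-phenylisoxazole | c1ccc(-c2ccon2)cc1 | starting material
12 | triisopropylsilyl trifluoromethanesulfonate | CC(C)[Si](OS(=O)(=O)C(F)(F)F)(C(C)C)C(C)C | starting material
13 | 5-lithio-3-phenylisoxazole (not isolated) | [Li]c1cc(-c2ccccc2)no1 | intermediate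
14 | lithium ethynolate (not isolated) | [Li+].[O-]C#C | intermediate
15 | (triisopropylsilyloxy)ethyne | C#CO[Si](C(C)C)(C(C)C)C(C)C | intermediate
16 | {6-[3-(allyloxy)-4-(benzyloxy)phenyl]-4-oxo-4H-pyran-2-yl}ketene (not isolated) | O=C=Cc1cc(=O)cc(-c2ccc(OCc3ccccc3)c(OCC=C)c2)o1 | intermediate
17 | 4-{6-[3-(allyloxy)-4-(benzyloxy)phenyl]-4-oxo-4H-pyran-2-yl}-3-(triisopropylsilyloxy)cyclobut-2-en-1-one (racemic; not isolated) | O=C1C=C(O[Si](C(C)C)(C(C)C)C(C)C)C1c1cc(=O)cc(-c2ccc(OCc3ccccc3)c(OCC=C)c2)o1 | intermediate
18 | 4-{6-[3-(allyloxy)-4-(benzyloxy)phenyl]-4-oxo-4H-pyran-2-yl}-3-(triisopropylsilyloxy)buta-1,3-dien-1-one (ketenyl carbon cis to the pyranone across C3=C4; not isolated) | O=C=C/C(O[Si](C(C)C)(C(C)C)C(C)C)=C\c1cc(=O)cc(-c2ccc(OCc3ccccc3)c(OCC=C)c2)o1 | intermediate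
19 | 3'-O-allyl-4'-O-benzyl-7-O-(triisopropylsilyl)luteolin | O=c1cc(-c2ccc(OCc3ccccc3)c(OCC=C)c2)oc2cc(O[Si](C(C)C)(C(C)C)C(C)C)cc(O)c12 | intermediate
20 | 4'-O-benzyl-7-O-(triisopropylsilyl)luteolin (not isolated) | O=c1cc(-c2ccc(OCc3ccccc3)c(O)c2)oc2cc(O[Si](C(C)C)(C(C)C)C(C)C)cc(O)c12 | intermediate
21 | 4'-O-benzylluteolin | O=c1cc(-c2ccc(OCc3ccccc3)c(O)c2)oc2cc(O)cc(O)c12 | intermediate
22 | 4'-O-benzylluteolin 7,3'-bis(hydrogen sulfate) | O=c1cc(-c2ccc(OCc3ccccc3)c(OS(=O)(=O)O)c2)oc2cc(OS(=O)(=O)O)cc(O)c12 | intermediate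
23 | luteolin 7,3'-disulfate | O=c1cc(-c2ccc(O)c(OS(=O)(=O)O)c2)oc2cc(OS(=O)(=O)O)cc(O)c12 | target

Total step count: 11. Longest linear sequence: 10 steps (1 to 23 through steps 1–6 and 8–11); step 7 is a one-step side branch.

Steps most likely to fail

1. Step 8. The pyranone may be excited along with the diazo group, the ketene may dimerise before it meets the alkyne, or closure onto the cross-conjugated pyranone carbon may be too slow and the dienylketene be diverted. The fallback builds ring C onto a ready-made ring A by known chemistry, sets out from 3 and comes back at 21. Haloform cleavage of 3 (NaOCl, NaOH, dioxane–H2O) would give 3-(allyloxy)-4-(benzyloxy)benzoic acid F1, and (COCl)2 with catalytic DMF its chloride, 3-(allyloxy)-4-(benzyloxy)benzoyl chloride F2. Acylation of the lithium polyanion of commercial 2',4',6'-trihydroxyacetophenone (LiN(SiMe3)2, THF, −78 → 25 °C; Baker–Venkataraman-type C-acylation) would give 1-[3-(allyloxy)-4-(benzyloxy)phenyl]-3-(2,4,6-trihydroxyphenyl)propane-1,3-dione F3. Cyclodehydration (AcOH, catalytic H2SO4, 90 °C) would close it to 3'-O-allyl-4'-O-benzylluteolin F4. Deallylation of F4 with Pd(PPh3)4 and a large excess of morpholine returns to the route at 21.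

2. Step 7. The unsubstituted ynolate may be silylated on carbon instead of oxygen, or may oligomerise before it is trapped. The fallback sets out from 12 and comes back at 19. Ethynyltrimethylsilane, n-BuLi and then LiOOtBu (oxygenation of the acetylide) would give lithium (trimethylsilyl)ethynolate F5, whose carbon terminus is shielded, so 12 should silylate it on oxygen to triisopropyl{[(trimethylsilyl)ethynyl]oxy}silane F6. F6 would take the place of 15 in step 8 and give 3'-O-allyl-4'-O-benzyl-7-O-(triisopropylsilyl)-6-(trimethylsilyl)luteolin F7. CF3CO2H in CH2Cl2 at 0 °C would remove the C6 silyl group by ipso-protodesilylation of the electron-rich ring and return to 19; any O7 silyl ether lost at this point converges on 21 after step 9.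

3. Step 10. Sulfation may be incomplete or unselective, and sulfate may be lost while a very polar salt is purified. The fallback replaces direct sulfation by protected sulfate diesters, sets out from 21 and comes back at 22. 2,2,2-Trichloroethyl chlorosulfate, Et3N and DMAP in THF would give the neutral, chromatographable 4'-O-benzylluteolin 7,3'-bis(2,2,2-trichloroethyl sulfate) F8, the chelated 5-hydroxyl again staying free. Reductive cleavage of both trichloroethyl groups (Zn, HCO2NH4, MeOH, 25 °C) would return to the route at 22.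

Further compounds
F1 | step 8 | 3-(allyloxy)-4-(benzyloxy)benzoic acid | OC(=O)c1ccc(OCc2ccccc2)c(OCC=C)c1
F2 | step 8 | 3-(allyloxy)-4-(benzyloxy)benzoyl chloride | O=C(Cl)c1ccc(OCc2ccccc2)c(OCC=C)c1
F3 | step 8 | 1-[3-(allyloxy)-4-(benzyloxy)phenyl]-3-(2,4,6-trihydroxyphenyl)propane-1,3-dione | O=C(CC(=O)c1c(O)cc(O)cc1O)c1ccc(OCc2ccccc2)c(OCC=C)c1
F4 | step 8 | 3'-O-allyl-4'-O-benzylluteolin | O=c1cc(-c2ccc(OCc3ccccc3)c(OCC=C)c2)oc2cc(O)cc(O)c12
F5 | step 7 | lithium (trimethylsilyl)ethynolate | [Li+].[O-]C#C[Si](C)(C)C
F6 | step 7 | triisopropyl{[(trimethylsilyl)ethynyl]oxy}silane | C[Si](C)(C)C#CO[Si](C(C)C)(C(C)C)C(C)C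
F7 | step 7 | 3'-O-allyl-4'-O-benzyl-7-O-(triisopropylsilyl)-6-(trimethylsilyl)luteolin | O=c1cc(-c2ccc(OCc3ccccc3)c(OCC=C)c2)oc2cc(O[Si](C(C)C)(C(C)C)C(C)C)c([Si](C)(C)C)c(O)c12
F8 | step 10 | 4'-O-benzylluteolin 7,3'-bis(2,2,2-trichloroethyl sulfate) | O=c1cc(-c2ccc(OCc3ccccc3)c(OS(=O)(=O)OCC(Cl)(Cl)Cl)c2)oc2cc(OS(=O)(=O)OCC(Cl)(Cl)Cl)cc(O)c12
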